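**Plan**

- Names: ring A is the cyclohexenedione and ring B the cyclopentane. Their shared atom is the central spiro carbon, the ring B CH beside it is the ring B methine, and C2 of the pinane is the pinane spiro carbon. In ring A the enone carbonyl lies between the central spiro carbon and the C-methyl carbon, and the saturated ketone lies between the central spiro carbon and the ring CMe2 carbon.
- Cuts: first the O–CH3 bond of the enol ether and the side-chain C–H (taken back to C–OH). Then two bonds of ring A, enone carbonyl carbon to C-methyl carbon and ring CMe2 carbon to saturated ketone carbon, which leaves a lactone ester and 2-methylpentan-3-one. Then the bond from the central spiro carbon to the ring B methine together with the lactone C–O bond, and last the bond from the pinane spiro carbon to its ring B CH2 and the C=C between the two future spiro carbons.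
- Forward: the pinane ring is bought as β-pinene. Conjugate addition makes the pinane spiro carbon quaternary. An oxidative radical cyclisation closes ring B and the lactone in one operation. A [3+3] double Claisen annulation closes ring A, and O-methylation and deoxygenation finish the route.
- Stereochemistry: the bridgeheads come from β-pinene. The pinane spiro carbon is set by addition anti to the gem-dimethyl bridge, the ring B methine in the radical closure, and the central spiro carbon by the cis lactonisation, after which it is carried unchanged.
- Enabling feature: the two carbonyl carbons on the central spiro carbon differ only in their remote neighbours (C–CH3 against CMe2), but the enone carbonyl is cis to the substituent on the ring B methine. A γ-lactone reaching over from that side chain can engage only this carbonyl, which marks it for the first acylation.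

Key step: step 5

Remark: the pinane unit of the target matches (1R,5R)-(+)-β-pinene, so this enantiomer of the terpene is taken as the purchasable chiral starting material; the enolised triketone formed in the key step is drawn as one of its two equilibrating enol tautomers.

**Route**

Step 1
Reactants: 1 (1R,5R)-(+)-β-pinene
Product: 2 (1S,5R)-(−)-nopinone
Conditions: O3, CH2Cl2/MeOH, −78 °C; then Me2S, −78 °C → rt
Reagents that add atoms: ozone, [O-][O+]=O
Why: Ozonolysis with reductive work-up cleaves the exocyclic C=C, the only π bond present, and touches neither bridgehead, so no stereocentre is formed or disturbed.

Step 2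
Reactants: 2 (1S,5R)-(−)-nopinone; 3 dimethyl malonate
Product: 4 dimethyl 2-[(1S,5R)-6,6-dimethylbicyclo[3.1.1]heptan-2-ylidene]malonate
Conditions: TiCl4, pyridine, THF, 0 °C → rt
Reagents that add atoms: none
Why: Knoevenagel condensation in its TiCl4/pyridine form, in which titanium activates the ketone, carries the malonate enolate and binds the water irreversibly, should give the tetrasubstituted alkylidene malonate from this cyclohexanone-like ketone without creating a stereocentre.

Step 3
Reactants: 4 alkylidene malonate; 5 5-bromo-2-methylpent-2-ene
Product: 7 dimethyl 2-[6,6-dimethyl-2-(4-methylpent-3-enyl)bicyclo[3.1.1]heptan-2-yl]malonate having the chain anti to the gem-dimethyl bridge, via homoprenyl Grignard reagent 6 (not isolated)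
Conditions: 5, Mg, THF, rt; then CuBr·SMe2 (20 mol%), 4, THF, −30 → 0 °C; 1 M HCl
Reagents that add atoms: none
Why: Copper-catalysed conjugate addition of a Grignard reagent to an alkylidene malonate; the organocopper species reaches C2 of the pinane from the face of the CH2 bridge because the inner methyl of the gem-dimethyl bridge covers the other face, which sets the quaternary pinane spiro carbon with the homoprenyl chain anti and the malonyl carbon syn to that bridge.

Step 4
Reactants: 7 homoprenyl malonate
Product: 8 cis-fused γ-lactone methyl ester of the spiro cyclopentane
Conditions: Mn(OAc)3·2H2O (2.2 equiv), Cu(OAc)2·H2O (20 mol%), AcOH, 70 °C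
Reagents that add atoms: none
Why: Mn(OAc)3-mediated oxidative free-radical cyclisation: trivalent manganese converts the malonate into its radical, which closes 5-exo-trig on the trisubstituted alkene through a chair-like transition state that keeps the CMe2 terminus on the side of the new ring facing C3 of the pinane, away from bridgehead C1 and the gem-dimethyl bridge (this sets the ring B methine), and divalent copper, turned over by manganese, oxidises the tertiary radical to the cation, which only the cis ester can capture, so that loss of its methyl group to acetate leaves the cis-fused γ-lactone and fixes the central spiro carbon.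

Step 5
Reactants: 8 lactone ester; 9 2-methylpentan-3-one
Product: 12 hydroxy enol triketone, via ethyl-side lithium enolate 10 (not isolated), via open-chain hydroxy diketone ester 11 (not isolated)
Conditions: 9 (3 equiv), LiN(iPr)2 (3 equiv), THF, −78 °C; 8, −78 → 0 °C; then LiN(iPr)2 (3 equiv), −78 °C → rt; cold 1 M HCl to pH 4
Reagents that add atoms: none
Why: LiN(iPr)2 deprotonates 9 at its CH2 group and the enolate 10 adds through that carbon to the lactone carbonyl of 8, the tetrahedral intermediate collapsing with release of the tertiary alkoxide (this forms the bond between the enone carbonyl carbon and the C-methyl carbon) to give 11 as its diketone enolate; the second charge of base removes the only remaining α-hydrogen, the isopropyl methine, and the tertiary carbon of the dianion attacks the methyl ester with loss of methoxide (this forms the bond between the ring CMe2 carbon and the saturated ketone carbon). The closest known reactions are the Claisen acylation of ketone enolates by lactones and the Dieckmann-type closure of β-diketone dianions onto esters that leads to cyclohexane-1,3,5-triones. Ring A closes in the 6-(enolendo)-exo-trig mode. No stereocentre is formed, since the central spiro carbon already carries two different carbonyl groups in 8 and keeps its configuration, while the C-methyl carbon ends up trigonal in the enol. The step needs the CH2 enolate to take the lactone and to leave the ester for the later carbanion: the γ-lactone, locked in the less stabilised E ester geometry, is the better acyl donor, neither carbonyl on the central spiro carbon can be enolised by the base, and kinetic deprotonation of 9 occurs on the ethyl side, so the carbonyl cis to the ring B side chain becomes the enone carbonyl and the ester carbon becomes the saturated ketone. Each acylation is pulled forward because its product, 11 and then 12, is at once converted into a stabilised enolate.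

Step 6
Reactants: 12 hydroxy enol triketone
Product: 13 vinylogous methyl ester (methoxy on the carbon between the C-methyl and ring CMe2 carbons) bearing the tertiary alcohol
Conditions: TMSCHN2 (2 M in hexanes), toluene/MeOH (4:1), 0 °C
Reagents that add atoms: trimethylsilyldiazomethane, C[Si](C)(C)C=[N+]=[N-]
Why: O-Methylation of a vinylogous acid by a diazoalkane, expected at the oxygen between the C-methyl and ring CMe2 carbons because the other enol oxygen is buried between the central spiro carbon and the cis CMe2OH group, whose hydroxyl hydrogen-bonds to it and so keeps the enol proton, and hence the methyl delivered within the ion pair, on the remote side.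

Step 7
Reactants: 13 vinylogous methyl ester alcohol
Product: 14 tertiary methyl oxalate of 13
Conditions: ClC(O)CO2Me, Et3N, 4-(dimethylamino)pyridine (cat.), CH2Cl2, 0 °C → rt
Reagents that add atoms: methyl chlorooxoacetate, COC(=O)C(=O)Cl
Why: Acylation of a tertiary alcohol by a highly reactive acid chloride under nucleophilic catalysis, with no competing site because the vinylogous acid is already capped and the basic medium cannot trigger ether exchange at ring A.

Step 8
Reactants: 14 tertiary methyl oxalate
Product: 15 CNP0307059.1 (target)
Conditions: Bu3SnH (2 equiv, 0.2 M), azobisisobutyronitrile (cat.), toluene, 110 °C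
Reagents that add atoms: none
Why: Barton-type radical deoxygenation of a tertiary alcohol through its methyl oxalate: the stannyl radical adds to the oxalate carbonyl, fragmentation releases the tertiary side-chain radical and this takes hydrogen from Bu3SnH, kept concentrated enough to outrun β-scission of the bond to the central spiro carbon, which leaves the ring B methine untouched because the radical is exocyclic to it and spares the vinylogous ester under neutral conditions.

**Compound list**

1 | (1R,5R)-(+)-β-pinene | C=C1CC[C@@H]2C[C@H]1C2(C)C | starting material
2 | (1S,5R)-(−)-nopinone, (1S,5R)-6,6-dimethylbicyclo[3.1.1]heptan-2-one | O=C1CC[C@@H]2C[C@H]1C2(C)C | intermediate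
3 | dimethyl malonate | COC(=O)CC(=O)OC | starting material
4 | dimethyl 2-[(1S,5R)-6,6-dimethylbicyclo[3.1.1]heptan-2-ylidene]malonate | COC(=O)C(C(=O)OC)=C1CC[C@@H]2C[C@H]1C2(C)C | intermediate
5 | 5-bromo-2-methylpent-2-ene | CC(C)=CCCBr | starting material
6 | 4-methylpent-3-enylmagnesium bromide (not isolated) | CC(C)=CCC[Mg]Br | intermediate
7 | dimethyl 2-[6,6-dimethyl-2-(4-methylpent-3-enyl)bicyclo[3.1.1]heptan-2-yl]malonate; bridgeheads as in 2, homoprenyl chain on the face of the CH2 bridge, malonyl carbon syn to the gem-dimethyl bridge | COC(=O)C(C(=O)OC)[C@@]1(CCC=C(C)C)CC[C@@H]2C[C@H]1C2(C)C | intermediate
8 | cis-fused lactone ester: ring B spiro to C2 of the pinane; the central spiro carbon carries CO2CH3 (cis to bridgehead C1) and the lactone carbonyl (cis to C3 of the pinane); the lactone oxygen sits on the CMe2 group at the ring B methine, which lies on the same face as the lactone carbonyl | O=C1OC(C)(C)[C@H]2CC[C@@]3(CC[C@@H]4C[C@H]3C4(C)C)[C@@]12C(=O)OC | intermediate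
9 | 2-methylpentan-3-one | CCC(=O)C(C)C | starting material
10 | lithium 2-methylpent-3-en-3-olate, the ethyl-side enolate of 9 (either geometry; not isolated) | CC=C(O[Li])C(C)C | intermediate
11 | open-chain hydroxy diketone ester: the central spiro carbon carries CO2CH3 and C(=O)CH(CH3)C(=O)CH(CH3)2, the latter cis to the C(CH3)2OH group on the ring B methine; epimers or enol at the CH(CH3) carbon (not isolated, present as its lithium enolate alkoxide) | CC(C)C(=O)C(C)C(=O)[C@@]2(C(=O)OC)[C@@H](C(C)(C)O)CC[C@@]21CC[C@@H]2C[C@H]1C2(C)C | intermediate
12 | enolised spiro triketone with rings A and B complete: enol OH on the carbon between the C-methyl and ring CMe2 carbons, C=O on both carbons attached to the central spiro carbon, C(CH3)2OH on the ring B methine cis to the carbonyl next to the C-methyl carbon | OC1=C(C)C(=O)[C@@]2(C(=O)C1(C)C)[C@@H](C(C)(C)O)CC[C@@]21CC[C@@H]2C[C@H]1C2(C)C | intermediate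
13 | methyl enol ether of 12 (OCH3 on the carbon between the C-methyl and ring CMe2 carbons) with the free tertiary alcohol | COC1=C(C)C(=O)[C@@]2(C(=O)C1(C)C)[C@@H](C(C)(C)O)CC[C@@]21CC[C@@H]2C[C@H]1C2(C)C | intermediate
14 | methyl oxalate of the tertiary alcohol of 13 | COC1=C(C)C(=O)[C@@]2(C(=O)C1(C)C)[C@@H](C(C)(C)OC(=O)C(=O)OC)CC[C@@]21CC[C@@H]2C[C@H]1C2(C)C | intermediate
15 | CNP0307059.1 | COC1=C(C)C(=O)[C@@]2(C(=O)C1(C)C)[C@@H](C(C)C)CC[C@@]21CC[C@@H]2C[C@H]1C2(C)C | target

**Count**

Total steps: 8. Longest linear sequence: 8 steps (1 → 15); 3, 5 and 9 are bought and enter directly.

**Steps most likely to fail**

1. Step 5. Acylation of a lactone carbonyl that sits on a quaternary carbon in a crowded spiro environment may be too slow, so that self-condensation of the enolate or attack at the ester takes over. The sequence may also stall after the first acylation because the tertiary carbanion fails to form or to close. The two C–C bonds would then be made in separate operations with a more reactive acceptor. Setting out from 8, iBu2AlH (1.1 equiv, CH2Cl2, −78 °C) should reduce the lactone, the more reactive of the two carbonyl groups, to the lactol F1. Its hydroxy aldehyde form undergoes aldol addition with enolate 10 (3 equiv, THF, −78 °C) to give the β-hydroxy ketone F2, which forms the bond between the future enone carbonyl carbon and the C-methyl carbon. Dess–Martin periodinane then oxidises the secondary carbinol, and the route is rejoined at 11, now isolated. Closure to 12 (the bond from the ring CMe2 carbon to the saturated ketone carbon) follows with LiN(iPr)2 (3 equiv) as in the second half of step 5, where base and temperature can be tuned without regard to the first acylation.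

2. Step 4. Facial discrimination in the 5-exo radical closure may be poor, giving the epimer at the ring B methine, or the tertiary cation may lose a proton faster than the ester captures it. The fallback replaces substrate control by reagent control and avoids the cation. Setting out from 7, Shi epoxidation of the trisubstituted alkene uses the L-series ketone 1,2:4,5-di-O-isopropylidene-β-L-erythro-2,3-hexodiulo-2,6-pyranose, the enantiomer expected from the spiro transition-state model to give the (S)-epoxide (KHSO5 as its triple salt 2KHSO5·KHSO4·K2SO4, K2CO3, MeCN/dimethoxymethane/H2O, 0 °C). This should give the (S)-epoxide F3. NaH (THF, 0 °C → reflux) then forms the malonate anion, which opens the epoxide 5-exo-tet at its secondary carbon with inversion. The tertiary alkoxide so released lactonises onto the cis ester with loss of methoxide, and the route is rejoined at 8.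

3. Step 6. Discrimination between the two enol oxygens may be insufficient, or the hydroxy vinylogous acid may cyclodehydrate onto the carbonyl next to the central spiro carbon before it is capped. The fallback moves the regiochemical decision to the end of the route and makes it thermodynamic. Setting out from 12, the methylation is run without regard to selectivity, giving 13 together with the regioisomeric enol ether F4 (methoxy on the carbon next to the central spiro carbon, carbonyl between the C-methyl and ring CMe2 carbons). The mixture is taken through steps 7 and 8, F4 passing through its oxalate F5 to the regioisomer of the target F6. The mixture of 15 and F6 is finally equilibrated with TsOH (cat.) in MeOH/HC(OMe)3 at 50 °C. With the hydroxyl gone nothing can intercept the oxocarbenium intermediates, and exchange through the mixed dimethyl ketal should funnel F6 into the less congested enol ether, which is where the route is rejoined at 15.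

**Further compounds**

F1 | step 5 | lactol from reduction of the lactone carbonyl of 8 (anomers), methyl ester retained | OC1OC(C)(C)[C@H]2CC[C@@]3(CC[C@@H]4C[C@H]3C4(C)C)[C@@]12C(=O)OC
F2 | step 5 | β-hydroxy ketone aldol adduct (carbinol on the former lactone carbon, ketone on the isopropyl side, epimers at the carbinol and CH(CH3) carbons) with CO2CH3 on the central spiro carbon and C(CH3)2OH on the ring B methine | CC(C)C(=O)C(C)C(O)[C@@]2(C(=O)OC)[C@@H](C(C)(C)O)CC[C@@]21CC[C@@H]2C[C@H]1C2(C)C
F3 | step 4 | (S)-epoxide of the homoprenyl malonate 7 | COC(=O)C(C(=O)OC)[C@@]1(CC[C@@H]3OC3(C)C)CC[C@@H]2C[C@H]1C2(C)C
F4 | step 6 | regioisomeric methyl enol ether of 12 (OCH3 on the carbon next to the central spiro carbon, C=O between the C-methyl and ring CMe2 carbons) with the free tertiary alcohol | O=C1C(C)=C(OC)[C@@]2(C(=O)C1(C)C)[C@@H](C(C)(C)O)CC[C@@]21CC[C@@H]2C[C@H]1C2(C)C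
F5 | step 6 | tertiary methyl oxalate of F4 | O=C1C(C)=C(OC)[C@@]2(C(=O)C1(C)C)[C@@H](C(C)(C)OC(=O)C(=O)OC)CC[C@@]21CC[C@@H]2C[C@H]1C2(C)C
F6 | step 6 | regioisomer of the target (OCH3 on the carbon next to the central spiro carbon, C=O between the C-methyl and ring CMe2 carbons, isopropyl on the ring B methine) | O=C1C(C)=C(OC)[C@@]2(C(=O)C1(C)C)[C@@H](C(C)C)CC[C@@]21CC[C@@H]2C[C@H]1C2(C)C
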